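Everything rests on cutting the C2–C3 bond of the dihydrofuran ring. C2 carries the ring oxygen O1 and is allylic to an exocyclic methylene whose inner carbon bears the formyl carbon. That pattern is what remains when a gamma-aryloxy allyl metal adds through its oxygenated carbon to an ortho aldehyde, which becomes C3. A copper-catalysed borylative cyclisation of an ortho-formyl aryloxyallene should therefore form C2–C3, close the dihydrofuran ring, set both ring stereocentres cis and leave an alkenyl–boron bond for the missing formyl carbon, all in one operation. The precursor is 5-acetyl-2-(propa-1,2-dien-1-yloxy)benzaldehyde, whose acetyl group is the latent (S)-carbinol.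

Key step: step 6

Remark: benzofuran numbering is used throughout (O1, C2, C3, C3a, C4 to C7, C7a); Bpin stands for 4,4,5,5-tetramethyl-1,3,2-dioxaborolan-2-yl.
Remark: the sense of induction of Ph-BPE in this intramolecular case cannot be predicted with confidence; (S,S)-Ph-BPE is written, and its mirror image is to be used if a trial run shows the (2S,3S) series.
Remark: the acetyl group is kept free in the precursor because it distinguishes the two secondary carbinols without protecting groups; both carbonyl groups are masked as dimethyl acetals only while the allene is made with base.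

Step 1
Reactants: 1 4-hydroxyacetophenone; 2 hexamethylenetetramine
Product: 3 5-acetyl-2-hydroxybenzaldehyde
Conditions: hexamethylenetetramine, CF3CO2H, 90 °C; then H2O, 60 °C
Reagents that add atoms: hexamethylenetetramine, C1N2CN3CN1CN(C2)C3 (formyl carbon); water, O (formyl oxygen)
Why: Duff formylation: the iminium electrophile released from hexamethylenetetramine in CF3CO2H substitutes the ring ortho to the phenol (the para position is blocked by the acetyl group) and hydrolysis of the resulting benzylic iminium gives the aldehyde.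

Step 2
Reactants: 3 5-acetyl-2-hydroxybenzaldehyde; 4 3-bromoprop-1-yne
Product: 5 5-acetyl-2-(prop-2-yn-1-yloxy)benzaldehyde
Conditions: K2CO3, DMF, rt
Reagents that add atoms: 3-bromoprop-1-yne, C#CCBr
Why: Williamson etherification: the acidic phenol is deprotonated by K2CO3 and alkylated at oxygen by the propargylic bromide in an SN2 reaction under conditions too mild for aldol condensation of the keto aldehyde.

Step 3
Reactants: 5 5-acetyl-2-(prop-2-yn-1-yloxy)benzaldehyde; 6 trimethyl orthoformate
Product: 7 4-(1,1-dimethoxyethyl)-2-(dimethoxymethyl)-1-(prop-2-yn-1-yloxy)benzene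
Conditions: HC(OMe)3, MeOH, TsOH·H2O (cat.), rt; Et3N quench; used crude
Reagents that add atoms: trimethyl orthoformate, COC(OC)OC; methanol, CO (the methoxy groups come from either)
Why: Acid-catalysed acetalisation with the orthoformate as water scavenger turns the aldehyde and the aryl ketone into base-stable dimethyl acetals so that the next step meets neither an enolisable ketone nor an electrophilic or nucleophilic oxygen function.

Step 4
Reactants: 7 4-(1,1-dimethoxyethyl)-2-(dimethoxymethyl)-1-(prop-2-yn-1-yloxy)benzene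
Product: 8 4-(1,1-dimethoxyethyl)-2-(dimethoxymethyl)-1-(propa-1,2-dien-1-yloxy)benzene
Conditions: KOtBu (0.3 equiv), THF, 0 °C to rt
Reagents that add atoms: none
Why: Base-catalysed propargyl-to-allenyl prototropic isomerisation is the standard entry to aryloxyallenes from aryl propargyl ethers and needs only catalytic alkoxide here because the substrate offers no more acidic C–H or O–H bond.

Step 5
Reactants: 8 4-(1,1-dimethoxyethyl)-2-(dimethoxymethyl)-1-(propa-1,2-dien-1-yloxy)benzene
Product: 9 5-acetyl-2-(propa-1,2-dien-1-yloxy)benzaldehyde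
Conditions: PPTS (cat.), acetone/H2O 10:1, 0 °C to rt
Reagents that add atoms: water, O (both carbonyl oxygens)
Why: Chemoselective acetal hydrolysis: both acetals ionise to aryl-stabilised oxocarbenium ions much faster than the electron-poor aryloxyallene is protonated at its central carbon so that buffered aqueous acid should unmask aldehyde and ketone without touching the allenyl ether.

Step 6
Reactants: 9 5-acetyl-2-(propa-1,2-dien-1-yloxy)benzaldehyde; 10 bis(pinacolato)diboron
Product: 13 1-{(2R,3R)-3-hydroxy-2-[1-(4,4,5,5-tetramethyl-1,3,2-dioxaborolan-2-yl)ethenyl]-2,3-dihydro-1-benzofuran-5-yl}ethan-1-one, via (Z)-2-boryl allylcopper 11 (not isolated), via O-boryl ether 12 (not isolated)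
Conditions: CuCl (5 mol %), (S,S)-Ph-BPE (6 mol %), NaOtBu (10 mol %), B2pin2 (1.05 equiv), THF, −20 °C to rt, no protic additive; aq. NH4Cl work-up
Reagents that add atoms: bis(pinacolato)diboron, CC1(C)OB(OC1(C)C)B1OC(C)(C)C(C)(C)O1
Why: Proposed new method: a bisphosphine-ligated LCu–Bpin, generated from CuCl, NaOtBu and B2pin2, should add syn across the terminal C=C of the allene from the face remote from the aryloxy group, placing boron on the central carbon and copper on CH2 to give the (Z)-2-boryl allylcopper 11, whose oxygen-bearing gamma carbon then attacks the ortho formyl group before the resulting Cu–O bond is borylated by B2pin2 to 12 with return of LCu–Bpin. The closest known reaction type is the copper-catalysed enantioselective three-component coupling of allenes, B2pin2 and aldehydes or ketones through 2-boryl allylcopper intermediates; what is new is the internal trapping by an aldehyde that is tethered through an aryloxy group on the allene. The dihydrofuran ring closes in a 5-exo-trig mode with respect to the C=O, through a closed chair-like six-membered transition state that contains copper. C2 and C3 are set together: their cis relation follows from the Z allylcopper (aryloxy group axial, aryl tether of the aldehyde equatorial) and their absolute configuration from the chiral ligand on copper. The step needs chemoselective insertion of the allene in the presence of two carbonyl groups, which the much higher rate of allene borylcupration should provide, and site selectivity for the aldehyde over the ketone, which the substrate secures because only the ortho formyl group lies within reach for a five-membered closure.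

Step 7
Reactants: 13 1-{(2R,3R)-3-hydroxy-2-[1-(Bpin)ethenyl]-2,3-dihydro-1-benzofuran-5-yl}ethan-1-one; 14 3-methylbutanoic anhydride
Product: 15 (2R,3R)-5-acetyl-2-[1-(Bpin)ethenyl]-2,3-dihydro-1-benzofuran-3-yl 3-methylbutanoate
Conditions: (iPrCH2CO)2O, Et3N, DMAP (cat.), CH2Cl2, 0 °C
Reagents that add atoms: 3-methylbutanoic anhydride, CC(C)CC(=O)OC(=O)CC(C)C
Why: DMAP-catalysed acyl transfer from the anhydride esterifies the secondary benzylic alcohol with retention because no bond to C3 is broken, and the mild base at 0 °C should not trigger elimination toward the benzofuran.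

Step 8
Reactants: 15 (2R,3R)-5-acetyl-2-[1-(Bpin)ethenyl]-2,3-dihydro-1-benzofuran-3-yl 3-methylbutanoate
Product: 16 (2R,3R)-5-[(1S)-1-hydroxyethyl]-2-[1-(Bpin)ethenyl]-2,3-dihydro-1-benzofuran-3-yl 3-methylbutanoate
Conditions: RuCl(p-cymene)[(S,S)-TsDPEN] (2 mol %), HCO2H/Et3N 5:2, CH2Cl2, 28 °C
Reagents that add atoms: none
Why: Asymmetric transfer hydrogenation of the aryl methyl ketone (Noyori–Ikariya type) with the (S,S)-configured catalyst should give the (S)-1-arylethanol under catalyst control, while ester, alkenyl boronate and the ring stereocentres are not touched.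

Step 9
Reactants: 16 (2R,3R)-5-[(1S)-1-hydroxyethyl]-2-[1-(Bpin)ethenyl]-2,3-dihydro-1-benzofuran-3-yl 3-methylbutanoate; 17 3-methylbut-2-enoic acid
Product: 18 (1S)-1-{(2R,3R)-3-[(3-methylbutanoyl)oxy]-2-[1-(Bpin)ethenyl]-2,3-dihydro-1-benzofuran-5-yl}ethyl 3-methylbut-2-enoate
Conditions: 3-methylbut-2-enoic acid, DCC, DMAP (cat.), CH2Cl2, 0 °C to rt
Reagents that add atoms: 3-methylbut-2-enoic acid, CC(C)=CC(=O)O
Why: Steglich esterification of the free acid avoids the acid chloride and strong amine base that could deconjugate the senecioyl unit through a vinylketene, and it acylates the alcohol oxygen without breaking the benzylic C–O bond so that the (S) centre is retained.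

Step 10
Reactants: 18 (1S)-1-{(2R,3R)-3-[(3-methylbutanoyl)oxy]-2-[1-(Bpin)ethenyl]-2,3-dihydro-1-benzofuran-5-yl}ethyl 3-methylbut-2-enoate; 19 bromochloromethane
Product: 22 (1S)-1-{(2R,3R)-2-(3-hydroxyprop-1-en-2-yl)-3-[(3-methylbutanoyl)oxy]-2,3-dihydro-1-benzofuran-5-yl}ethyl 3-methylbut-2-enoate, via chloromethyl borate complex 20 (not isolated), via allylboronate 21 (not isolated)
Conditions: BrCH2Cl, n-BuLi (added last, dropwise), THF, −78 °C to rt; then NaBO3·4H2O, THF/H2O, rt
Reagents that add atoms: bromochloromethane, ClCBr (CH2); sodium perborate, [Na+].[O-]OB=O (hydroxyl oxygen)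
Why: Matteson homologation: chloromethyllithium generated in the presence of the boronate should be captured at boron faster than at the hindered or conjugated ester carbonyls, the ate complex 20 rearranges by 1,2-migration of the alkenyl group with loss of chloride to the allylboronate 21, and perborate then oxidises the C–B bond to the primary allylic alcohol under conditions mild enough for both esters.

Step 11
Reactants: 22 (1S)-1-{(2R,3R)-2-(3-hydroxyprop-1-en-2-yl)-3-[(3-methylbutanoyl)oxy]-2,3-dihydro-1-benzofuran-5-yl}ethyl 3-methylbut-2-enoate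
Product: 23 (1S)-1-{(2R,3R)-3-[(3-methylbutanoyl)oxy]-2-(3-oxoprop-1-en-2-yl)-2,3-dihydro-1-benzofuran-5-yl}ethyl 3-methylbut-2-enoate
Conditions: MnO2 (activated, excess), CH2Cl2, rt
Reagents that add atoms: none
Why: Allylic oxidation with MnO2 is selective for the primary allylic alcohol and runs at neutral pH so that the enal should form without over-oxidation and without acid or base that could eliminate the C3 ester toward the benzofuran or ionise the benzylic ester.

Compound list

1 | 4-hydroxyacetophenone | CC(=O)c1ccc(O)cc1 | starting material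
2 | hexamethylenetetramine | C1N2CN3CN1CN(C2)C3 | starting material
3 | 5-acetyl-2-hydroxybenzaldehyde | CC(=O)c1ccc(O)c(C=O)c1 | intermediate
4 | 3-bromoprop-1-yne | C#CCBr | starting material
5 | 5-acetyl-2-(prop-2-yn-1-yloxy)benzaldehyde | CC(=O)c1ccc(OCC#C)c(C=O)c1 | intermediate
6 | trimethyl orthoformate | COC(OC)OC | starting material
7 | 4-(1,1-dimethoxyethyl)-2-(dimethoxymethyl)-1-(prop-2-yn-1-yloxy)benzene | COC(OC)c1cc(C(C)(OC)OC)ccc1OCC#C | intermediate
8 | 4-(1,1-dimethoxyethyl)-2-(dimethoxymethyl)-1-(propa-1,2-dien-1-yloxy)benzene | COC(OC)c1cc(C(C)(OC)OC)ccc1OC=C=C | intermediate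
9 | 5-acetyl-2-(propa-1,2-dien-1-yloxy)benzaldehyde (precursor of the key step) | C=C=COc1ccc(C(C)=O)cc1C=O | intermediate
10 | bis(pinacolato)diboron | CC1(C)OB(OC1(C)C)B1OC(C)(C)C(C)(C)O1 | starting material
11 | {(2Z)-3-(4-acetyl-2-formylphenoxy)-2-(Bpin)prop-2-en-1-yl}copper, Ph-BPE on copper not drawn | [Cu]C/C(B1OC(C)(C)C(C)(C)O1)=C\Oc1ccc(C(C)=O)cc1C=O | intermediate (not isolated)
12 | 1-{(2R,3R)-2-[1-(Bpin)ethenyl]-3-[(4,4,5,5-tetramethyl-1,3,2-dioxaborolan-2-yl)oxy]-2,3-dihydro-1-benzofuran-5-yl}ethan-1-one | C=C(B3OC(C)(C)C(C)(C)O3)[C@H]1Oc2ccc(C(C)=O)cc2[C@H]1OB1OC(C)(C)C(C)(C)O1 | intermediate (not isolated)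
13 | 1-{(2R,3R)-3-hydroxy-2-[1-(4,4,5,5-tetramethyl-1,3,2-dioxaborolan-2-yl)ethenyl]-2,3-dihydro-1-benzofuran-5-yl}ethan-1-one (product of the key step) | C=C(B3OC(C)(C)C(C)(C)O3)[C@H]1Oc2ccc(C(C)=O)cc2[C@H]1O | intermediate
14 | 3-methylbutanoic anhydride | CC(C)CC(=O)OC(=O)CC(C)C | starting material
15 | (2R,3R)-5-acetyl-2-[1-(Bpin)ethenyl]-2,3-dihydro-1-benzofuran-3-yl 3-methylbutanoate | C=C(B3OC(C)(C)C(C)(C)O3)[C@H]1Oc2ccc(C(C)=O)cc2[C@H]1OC(=O)CC(C)C | intermediate
16 | (2R,3R)-5-[(1S)-1-hydroxyethyl]-2-[1-(Bpin)ethenyl]-2,3-dihydro-1-benzofuran-3-yl 3-methylbutanoate | C=C(B3OC(C)(C)C(C)(C)O3)[C@H]1Oc2ccc([C@H](C)O)cc2[C@H]1OC(=O)CC(C)C | intermediate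
17 | 3-methylbut-2-enoic acid | CC(C)=CC(=O)O | starting material
18 | (1S)-1-{(2R,3R)-3-[(3-methylbutanoyl)oxy]-2-[1-(Bpin)ethenyl]-2,3-dihydro-1-benzofuran-5-yl}ethyl 3-methylbut-2-enoate | C=C(B3OC(C)(C)C(C)(C)O3)[C@H]1Oc2ccc([C@H](C)OC(=O)C=C(C)C)cc2[C@H]1OC(=O)CC(C)C | intermediate
19 | bromochloromethane | ClCBr | starting material
20 | lithium borate complex of 18 that carries a chloromethyl group on the tetracoordinate boron | [Li+].C=C([B-]3(CCl)OC(C)(C)C(C)(C)O3)[C@H]1Oc2ccc([C@H](C)OC(=O)C=C(C)C)cc2[C@H]1OC(=O)CC(C)C | intermediate (not isolated)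
21 | (1S)-1-{(2R,3R)-3-[(3-methylbutanoyl)oxy]-2-[3-(Bpin)prop-1-en-2-yl]-2,3-dihydro-1-benzofuran-5-yl}ethyl 3-methylbut-2-enoate | C=C(CB3OC(C)(C)C(C)(C)O3)[C@H]1Oc2ccc([C@H](C)OC(=O)C=C(C)C)cc2[C@H]1OC(=O)CC(C)C | intermediate (not isolated)
22 | (1S)-1-{(2R,3R)-2-(3-hydroxyprop-1-en-2-yl)-3-[(3-methylbutanoyl)oxy]-2,3-dihydro-1-benzofuran-5-yl}ethyl 3-methylbut-2-enoate | C=C(CO)[C@H]1Oc2ccc([C@H](C)OC(=O)C=C(C)C)cc2[C@H]1OC(=O)CC(C)C | intermediate
23 | (1S)-1-{(2R,3R)-3-[(3-methylbutanoyl)oxy]-2-(3-oxoprop-1-en-2-yl)-2,3-dihydro-1-benzofuran-5-yl}ethyl 3-methylbut-2-enoate (CNP0325942.1) | C=C(C=O)[C@H]1Oc2ccc([C@H](C)OC(=O)C=C(C)C)cc2[C@H]1OC(=O)CC(C)C | target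

Total step count: 11.
Longest linear sequence: 11 steps, from 4-hydroxyacetophenone 1 to 23.

Steps most likely to fail

Step 6 (Proposed new method). The LCu–Bpin species may add to the aldehyde in competition with the allene. The allylcopper may be protonated or lose its Z geometry before ring closure. Turnover may stall at the hindered Cu–O stage, or facial selectivity may be poor. The fallback uses known reaction types and sets out from 9. Diboration of the allene with 10 under Pt(dba)2 and PCy3 in toluene (zerovalent platinum, bulky phosphine to direct addition to the terminal C=C) should give the allyl/alkenyl bis-boronate 5-acetyl-2-{[(1Z)-2,3-bis(Bpin)prop-1-en-1-yl]oxy}benzaldehyde F1. Its allylboronate unit should add to the ortho aldehyde on gentle warming through a closed transition state (intramolecular allylboration), giving the racemic cis O-boryl ether F2, which aqueous work-up converts into the racemic cis alcohol F3. An acylative kinetic resolution of F3 with 14, iPr2NEt and a chiral isothiourea acyl-transfer catalyst (benzotetramisole, in the enantiomer that acylates the (2R,3R) alcohol faster) should then deliver the ester directly and leave the (2S,3S) alcohol F4 behind. The fallback comes back to the route at 15.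

Step 10. The lithium carbenoid or n-BuLi may attack the ester carbonyls or deprotonate next to them in competition with ate-complex formation, and the ate complex may fragment by loss of the aryloxide with opening of the dihydrofuran ring. The fallback sets out from 18. A Suzuki–Miyaura methylation with iodomethane (PdCl2(dppf), K3PO4, DMF/H2O, 60 °C) should give the isopropenyl compound (1S)-1-{(2R,3R)-3-[(3-methylbutanoyl)oxy]-2-(prop-1-en-2-yl)-2,3-dihydro-1-benzofuran-5-yl}ethyl 3-methylbut-2-enoate F5. Allylic oxidation of F5 with catalytic SeO2 and tBuOOH in CH2Cl2 (Riley oxidation; the ene step prefers the methyl group over the C2 methine) should hydroxylate the isopropenyl methyl group. The fallback comes back at 22; any aldehyde formed alongside is already 23.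

Step 5. Acid-promoted hydration of the allenyl ether may compete with acetal cleavage, or the ketone may be unmasked incompletely. The fallback replaces acetal masking by redox masking and sets out from 5. NaBH4 in MeOH at 0 °C should reduce both carbonyl groups to the diol 1-[3-(hydroxymethyl)-4-(prop-2-yn-1-yloxy)phenyl]ethan-1-ol F6. KOtBu in THF (in excess over the two hydroxyl groups, kept at or below rt to limit addition of the alkoxide to the allene) should isomerise it to the allenyl ether 1-[3-(hydroxymethyl)-4-(propa-1,2-dien-1-yloxy)phenyl]ethan-1-ol F7. MnO2 in CH2Cl2 should then oxidise both benzylic alcohols. The fallback comes back at 9.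

Further compounds

F1 | step 6 | 5-acetyl-2-{[(1Z)-2,3-bis(4,4,5,5-tetramethyl-1,3,2-dioxaborolan-2-yl)prop-1-en-1-yl]oxy}benzaldehyde | O=Cc1cc(C(C)=O)ccc1O/C=C(B1OC(C)(C)C(C)(C)O1)\CB1OC(C)(C)C(C)(C)O1
F2 | step 6 | racemic cis O-boryl ether, the racemate of 12, written as both enantiomers | C=C(B3OC(C)(C)C(C)(C)O3)[C@H]1Oc2ccc(C(C)=O)cc2[C@H]1OB1OC(C)(C)C(C)(C)O1.C=C(B3OC(C)(C)C(C)(C)O3)[C@@H]1Oc2ccc(C(C)=O)cc2[C@@H]1OB1OC(C)(C)C(C)(C)O1
F3 | step 6 | racemic cis alcohol, the racemate of 13, written as both enantiomers | C=C(B3OC(C)(C)C(C)(C)O3)[C@H]1Oc2ccc(C(C)=O)cc2[C@H]1O.C=C(B3OC(C)(C)C(C)(C)O3)[C@@H]1Oc2ccc(C(C)=O)cc2[C@@H]1O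
F4 | step 6 | 1-{(2S,3S)-3-hydroxy-2-[1-(4,4,5,5-tetramethyl-1,3,2-dioxaborolan-2-yl)ethenyl]-2,3-dihydro-1-benzofuran-5-yl}ethan-1-one | C=C(B3OC(C)(C)C(C)(C)O3)[C@@H]1Oc2ccc(C(C)=O)cc2[C@@H]1O
F5 | step 10 | (1S)-1-{(2R,3R)-3-[(3-methylbutanoyl)oxy]-2-(prop-1-en-2-yl)-2,3-dihydro-1-benzofuran-5-yl}ethyl 3-methylbut-2-enoate | C=C(C)[C@H]1Oc2ccc([C@H](C)OC(=O)C=C(C)C)cc2[C@H]1OC(=O)CC(C)C
F6 | step 5 | 1-[3-(hydroxymethyl)-4-(prop-2-yn-1-yloxy)phenyl]ethan-1-ol, racemic at the carbinol | CC(O)c1ccc(OCC#C)c(CO)c1
F7 | step 5 | 1-[3-(hydroxymethyl)-4-(propa-1,2-dien-1-yloxy)phenyl]ethan-1-ol, racemic at the carbinol | CC(O)c1ccc(OC=C=C)c(CO)c1
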